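Read the violet run against the red one before arguing about coupling partner, and ask what a flask can still hold at its end.

| setting | red | violet | Tuesday's | Sunday's | Wednesday's | Thursday's | Monday's |
|---|---|---|---|---|---|---|---|
| substrate | 20 mM | 20 mM | 20 mM | 20 mM | 20 mM | 20 mM | 20 mM |
| coupling partner | 72 mM | 1300 mM | 50.0 mM | 100 mM | 200 mM | 400 mM | 800 mM |
| catalyst | 100 µM | 100 µM | 100 µM | 100 µM | 100 µM | 100 µM | 100 µM |
| remark | run made earlier | run made earlier |  |  |  |  |  |
| time |  |  | 30 h | 30 h | 30 h | 30 h | 30 h |

- red (time / h: target / %, substrate / %): 8.00: 28, 23; 15.0: 21, 4; 25.0: 9, 2; 30.0: 7, 2
- violet (time / h: target / %, substrate / %): 2.50: 2, 65; 6.00: 1, 35; 12.0: 0, 10; 30.0: 0, 0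

(scatter of a reading: 2 percentage points)

- percent here means substrate units held: one side product counts as two
- what is said of target includes crystals
- crystals is a solid; its amount is given per volume of the solution
- candidate steps: coupling partner + catalyst + intermediate -> catalyst + target; substrate + intermediate -> side product; crystals <-> target; coupling partner + catalyst + target -> catalyst + over-reaction product; substrate + catalyst <-> catalyst + intermediate
- "hardly changes" means that all values lie within two and a half points (for a concentration: within two and a half percent of the largest)

1. amount of target at the end, in percent of the substrate charged for Tuesday's, Sunday's, Wednesday's, Thursday's, Monday's, in this order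
2. the shape of the row from first to last (falls, then rises / rises, then falls / rises all the way / falls all the way / hardly changes)

Ines and Paul disagree about this row. Ines reads the red run: at 8.00 h target stands at 28 % and substrate at 23 %, so 49.0 % of the charge has gone elsewhere. She books that as side product, which more coupling partner should prevent, so her row climbs.

Paul reads the violet run. At 2.50 h substrate is down to 65 % while target shows 2 %, a rough reading with a scatter of 2 percentage points. That reading gives a substrate decay of 0.172 h⁻¹, and the red run's reading at 8.00 h gives 0.184 h⁻¹, although the two partner charges differ by a factor of 18.1. So this decay looks pseudo-first-order, with partner hardly hurrying it.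

Paul then assumes that target burns on in proportion to c(coupling partner). His measure is the balance charge, the c(coupling partner) at which target burns away just as fast as substrate decays. Taking feed and burning as level in the violet run, he multiplies its charge by its target-to-substrate reading and gets 40.0 mM.

With the substrate and catalyst charges as they stand here, and well above that charge, he takes target as a standing share of the substrate left, namely the balance charge divided by c(coupling partner) minus the balance charge. Monday's charge lies far above it, so his share for Monday's flask is 5.26 %. Substrate left after 30 h should be 0.569 %, which gives Paul 0.0299 % of target in Monday's flask.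

Near the balance charge his rule is weak. For the red run it gives 0.711 %, yet the reading at 30.0 h is 7 %. Paul therefore commits to a falling row, starting above the red reading and ending at his Monday's figure.

The forecast, from the same side but with its own numbers, reads 17 %, 3 %, 0 %, 0 % and 0 %, shape falls all the way, on the ground of “the drain, proportional to partner”.

The simulation gives 16.4 %, 2.32 %, 0.285 %, 0.0814 % and 0.0324 %, shape falls all the way.

    coupling partner + catalyst + intermediate → catalyst + target (k = 726 L² mol⁻² min⁻¹)
    substrate + intermediate → side product (k = 0.0306 L mol⁻¹ min⁻¹)
    crystals ⇌ target, rate k3*(cs3 - [target]) while solid is left; crystals form when [target] > cs3 (solubility = 16.0 mM, k = 0.0512 min⁻¹)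
    coupling partner + catalyst + target → catalyst + over-reaction product (k = 595 L² mol⁻² min⁻¹)
    substrate + catalyst ⇌ catalyst + intermediate (K = 6.85, k = 30.5 L mol⁻¹ min⁻¹)

The passing of target into over-reaction product is the main reason for the low end values of Monday's and Tuesday's flasks: without that step Monday's flask ends with 98.6 % of target instead of 0.0324 %, and Tuesday's with 85.8 % instead of 16.4 %. Ines's rise belongs to these two flasks with that step taken away. For Thursday's flask, the balance charge and the 0.446 % of substrate left give 0.0495 % of target, and that flask holds 0.0814 %.

The numbers in the tables are simulated from invented constants; noise was put on by code.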